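**Retrosynthetic overview**
1. 28 ⇐ 27 (hydrogenolysis) ⇐ closure of two ketals onto C2 of two 2-methoxy-4-arylchroman-3-ols fused to the central ring A (25).
2. Key disconnection, done on both arms in one operation: each C4–aryl bond comes from a 1,2-aryl shift (epoxide semipinacol) in a 3-aryl-2-methoxy-2H-chromene (22). Asymmetric epoxidation fixes C4, hydride reduction fixes C3, ketal closure fixes C2.
3. 22 ⇐ dialdehyde 6 (central ring A, from protected resorcinol 1 by C–H borylation/oxidation and double ortho-formylation) + aryl benzyl ketones 15 and 18 (Pd α-arylation of acetophenone 8).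
4. Lower flavan unit 13 ⇐ aryl ether epoxide 12 ⇐ Sharpless kinetic resolution of allylic alcohol 10 (from protected catechol 7).
5. Ring order: ring C of the lower unit → two pyran rings on the central ring A → two 1,2-shifts → the two dioxabicyclo[3.3.1]nonane ketals.

Assumption: 1 and 7 are bought as the MOM- and benzyl-protected forms of resorcinol and catechol (otherwise one etherification each from the diphenol).

Step 1
Reactants: 1 1,3-bis(methoxymethoxy)benzene
Product: 3 3,5-bis(methoxymethoxy)phenol, via arylboronic pinacol ester 2 (not isolated)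
Conditions: [Ir(OMe)(cod)]2 (1.5 mol %), dtbpy, B2pin2 (0.55 equiv), THF, 80 °C; then H2O2, aq. NaOH, 0 °C
Reagents that add atoms: bis(pinacolato)diboron, CC1(C)OB(OC1(C)C)B1OC(C)(C)C(C)(C)O1; hydrogen peroxide, OO
Why: Sterically controlled iridium-catalysed C–H borylation goes to C5, the only C–H not ortho to an OMOM group, and oxidation of the C–B bond gives the phloroglucinol oxygen pattern (one-pot C–H borylation/oxidation).

Step 2
Reactants: 3 3,5-bis(methoxymethoxy)phenol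
Product: 4 2-hydroxy-4,6-bis(methoxymethoxy)benzene-1,3-dicarbaldehyde
Conditions: MgCl2, Et3N, (CH2O)n (excess), MeCN, reflux
Reagents that add atoms: formaldehyde (as paraformaldehyde), C=O
Why: Magnesium phenoxide-directed ortho-formylation (Casnati–Skattebøl) delivers formaldehyde only ortho to the free OH, so both formyl groups flank the future 5-oxygen of the central ring.

Step 3
Reactants: 4 2-hydroxy-4,6-bis(methoxymethoxy)benzene-1,3-dicarbaldehyde
Product: 5 2-(benzyloxy)-4,6-bis(methoxymethoxy)benzene-1,3-dicarbaldehyde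
Conditions: BnBr, K2CO3, DMF, 60 °C
Reagents that add atoms: benzyl bromide, BrCc1ccccc1
Why: Williamson etherification blocks the central phenol so that it cannot later compete for ketal formation.

Step 4
Reactants: 5 2-(benzyloxy)-4,6-bis(methoxymethoxy)benzene-1,3-dicarbaldehyde
Product: 6 2-(benzyloxy)-4,6-dihydroxybenzene-1,3-dicarbaldehyde
Conditions: HCl (cat.), MeOH, 50 °C; aqueous work-up
Reagents that add atoms: none
Why: Acid methanolysis of the two MOM acetals frees the two outer phenols, each ortho to one formyl group, while the benzyl ether is untouched.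

Step 5
Reactants: 7 1,2-bis(benzyloxy)benzene
Product: 8 1-[3,4-bis(benzyloxy)phenyl]ethan-1-one
Conditions: Ac2O, Sc(OTf)3 (5 mol %), MeNO2, 50 °C
Reagents that add atoms: acetic anhydride, CC(=O)OC(C)=O
Why: Friedel–Crafts acylation occurs para to an ether oxygen of the activated catechol ring, and the catalytic Lewis acid spares the benzyl ethers.

Step 6
Reactants: 7 1,2-bis(benzyloxy)benzene
Product: 9 3,4-bis(benzyloxy)benzaldehyde
Conditions: Cl2CHOMe, TiCl4, CH2Cl2, −78 to 0 °C; then H2O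
Reagents that add atoms: dichloromethyl methyl ether, COC(Cl)Cl; water, O
Why: Rieche formylation of the dialkoxybenzene goes para to an ether oxygen, as for veratrole.

Step 7
Reactants: 9 3,4-bis(benzyloxy)benzaldehyde
Product: 10 rac-1-[3,4-bis(benzyloxy)phenyl]prop-2-en-1-ol
Conditions: CH2=CHMgBr, THF, −78 to 0 °C
Reagents that add atoms: vinylmagnesium bromide, C=C[Mg]Br
Why: Grignard 1,2-addition gives the secondary allylic alcohol needed for kinetic resolution.

Step 8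
Reactants: 10 rac-1-[3,4-bis(benzyloxy)phenyl]prop-2-en-1-ol
Product: 11 (S)-[3,4-bis(benzyloxy)phenyl][(2R)-oxiran-2-yl]methanol
Conditions: Ti(OiPr)4, L-(+)-DIPT, t-BuOOH (0.55 equiv), 4 Å MS, CH2Cl2, −20 °C
Reagents that add atoms: tert-butyl hydroperoxide, CC(C)(C)OO
Why: Sharpless kinetic resolution with L-(+)-tartrate epoxidizes the (R)-alcohol fast and gives the erythro (1S,2R) epoxy alcohol, which sets the future C3 of the lower unit and leaves the (S)-alcohol behind.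

Step 9
Reactants: 11 (S)-[3,4-bis(benzyloxy)phenyl][(2R)-oxiran-2-yl]methanol; 3 3,5-bis(methoxymethoxy)phenol
Product: 12 (2R)-2-{(R)-[3,4-bis(benzyloxy)phenyl][3,5-bis(methoxymethoxy)phenoxy]methyl}oxirane
Conditions: PPh3, DIAD, THF, 0 °C
Reagents that add atoms: none
Why: Mitsunobu etherification inverts the benzylic carbinol and so sets the future C2 of the lower unit as R.

Step 10
Reactants: 12 (2R)-2-{(R)-[3,4-bis(benzyloxy)phenyl][3,5-bis(methoxymethoxy)phenoxy]methyl}oxirane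
Product: 13 (2R,3R)-2-[3,4-bis(benzyloxy)phenyl]-5,7-bis(methoxymethoxy)chroman-3-ol
Conditions: AuCl3 (5 mol %), AgOTf (15 mol %), ClCH2CH2Cl, rt
Reagents that add atoms: none
Why: The 6-endo Friedel–Crafts epoxide–arene cyclization attacks the terminal epoxide carbon from either of the two equivalent ortho positions and closes ring C without touching the two stereocentres, giving the 2,3-cis (epicatechin) flavan-3-ol.

Step 11
Reactants: 13 (2R,3R)-2-[3,4-bis(benzyloxy)phenyl]-5,7-bis(methoxymethoxy)chroman-3-ol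
Product: 14 (2R,3R)-2-[3,4-bis(benzyloxy)phenyl]-8-bromo-5,7-bis(methoxymethoxy)chroman-3-ol
Conditions: NBS, CH2Cl2, −78 to 0 °C
Reagents that add atoms: N-bromosuccinimide, O=C1CCC(=O)N1Br
Why: Electrophilic bromination goes to C8, the most nucleophilic ring A position of 5,7-dioxygenated flavans.

Step 12
Reactants: 14 (2R,3R)-2-[3,4-bis(benzyloxy)phenyl]-8-bromo-5,7-bis(methoxymethoxy)chroman-3-ol; 8 1-[3,4-bis(benzyloxy)phenyl]ethan-1-one
Product: 15 1-[3,4-bis(benzyloxy)phenyl]-2-{(2R,3R)-2-[3,4-bis(benzyloxy)phenyl]-3-hydroxy-5,7-bis(methoxymethoxy)chroman-8-yl}ethan-1-one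
Conditions: Pd2(dba)3 (2.5 mol %), XPhos, NaOt-Bu (2.5 equiv), toluene, 80 °C
Reagents that add atoms: none
Why: Palladium-catalysed ketone α-arylation (Buchwald–Hartwig type) joins the methyl ketone to C8, and the hindered product methylene resists a second arylation.

Step 13
Reactants: 3 3,5-bis(methoxymethoxy)phenol
Product: 16 1,3,5-tris(methoxymethoxy)benzene
Conditions: NaH, MOMCl, DMF, 0 °C
Reagents that add atoms: chloromethyl methyl ether, COCCl
Why: O-alkylation gives a symmetric, acid-releasable ring A precursor for the upper unit.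

Step 14
Reactants: 16 1,3,5-tris(methoxymethoxy)benzene
Product: 17 2-bromo-1,3,5-tris(methoxymethoxy)benzene
Conditions: NBS, MeCN, 0 °C
Reagents that add atoms: N-bromosuccinimide, O=C1CCC(=O)N1Br
Why: Electrophilic monobromination has no regiochemical issue because the three ring positions are equivalent.

Step 15
Reactants: 17 2-bromo-1,3,5-tris(methoxymethoxy)benzene; 8 1-[3,4-bis(benzyloxy)phenyl]ethan-1-one
Product: 18 1-[3,4-bis(benzyloxy)phenyl]-2-[2,4,6-tris(methoxymethoxy)phenyl]ethan-1-one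
Conditions: Pd2(dba)3 (2.5 mol %), XPhos, NaOt-Bu, toluene, 80 °C
Reagents that add atoms: none
Why: The same palladium-catalysed α-arylation gives the second aryl benzyl ketone.

Step 16
Reactants: 6 2-(benzyloxy)-4,6-dihydroxybenzene-1,3-dicarbaldehyde (3 equiv, excess recovered); 18 1-[3,4-bis(benzyloxy)phenyl]-2-[2,4,6-tris(methoxymethoxy)phenyl]ethan-1-one
Product: 20 5-(benzyloxy)-2-[3,4-bis(benzyloxy)phenyl]-7-hydroxy-2-methoxy-3-[2,4,6-tris(methoxymethoxy)phenyl]-2H-chromene-6-carbaldehyde (C2 epimers), via aldol adduct 19 (not isolated)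
Conditions: LiN(SiMe3)2 (3.2 equiv), THF, −78 to 0 °C; AcOH quench; then PPTS (cat.), MeOH, 4 Å MS, rt
Reagents that add atoms: methanol, CO
Why: Aldol addition of the lithium enolate to one formyl group, then acid-catalysed dehydration and ring closure by the only ortho OH, gives the 2H-chromen-2-ol, which is trapped as its methyl ketal (aldol condensation/oxa-cyclization).

Step 17
Reactants: 20 mono-chromene aldehyde; 15 aryl benzyl ketone of the lower unit
Product: 22 5-(benzyloxy)-2,8-bis[3,4-bis(benzyloxy)phenyl]-2,8-dimethoxy-3-{(2R,3R)-2-[3,4-bis(benzyloxy)phenyl]-3-hydroxy-5,7-bis(methoxymethoxy)chroman-8-yl}-7-[2,4,6-tris(methoxymethoxy)phenyl]-2H,8H-pyrano[3,2-g]chromene (C2/C8 epimers), via aldol adduct 21 (not isolated)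
Conditions: LiN(SiMe3)2 (3.2 equiv), THF, −78 to 0 °C; AcOH quench; then PPTS (cat.), MeOH, 4 Å MS, rt
Reagents that add atoms: methanol, CO
Why: The same aldol condensation/oxa-cyclization on the remaining salicylaldehyde unit builds the second 3-aryl-2-methoxy-2H-chromene, whose two ketal centres are erased again in step 20.

Step 18
Reactants: 22 bis(3-aryl-2-methoxy-2H-chromene)
Product: 24 5-(benzyloxy)-2,8-bis[3,4-bis(benzyloxy)phenyl]-2,8-dimethoxy-4-(lower flavan-8-yl)-6-[2,4,6-tris(methoxymethoxy)phenyl]-pyrano[3,2-g]chromene-3,7(4H,6H)-dione (C4 and C6 as in the SMILES; C2/C8 epimers), via bis-epoxide 23 (not isolated)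
Conditions: [N,N′-bis(3,5-di-tert-butylsalicylidene)-trans-cyclohexane-1,2-diaminato]manganese chloride (10 mol %, using the enantiomer that gives 23), mCPBA (2.4 equiv), N-methylmorpholine N-oxide, CH2Cl2, −78 °C; then BF3·OEt2 (20 mol %), −78 to −40 °C
Reagents that add atoms: 3-chloroperoxybenzoic acid, OOC(=O)c1cccc(Cl)c1
Why: Proposed new method: the salen manganese oxo species epoxidizes each chromene C3=C4 bond on the face set by the catalyst enantiomer; BF3 then ionizes the C4–O bond toward the trioxygenated central ring, and the electron-rich aryl on C3 shifts to C4 on the face opposite the departing oxygen while C3 becomes the ketone (the ketal carbon C2 is a poor migrating group), so each 1,2-aryl shift forms the C4–aryl bond with the configuration dictated by the epoxide face; the closest known chemistry is the Lewis acid semipinacol (Meinwald-type) rearrangement of aryl epoxides to α-aryl ketones together with the Jacobsen epoxidation of chromenes.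

Step 19
Reactants: 24 bis(4-aryl-2-methoxychroman-3-one)
Product: 25 corresponding 3,7-diol, each OH cis to the neighbouring 4- or 6-aryl group
Conditions: NaBH4, THF–MeOH, −20 °C
Reagents that add atoms: none
Why: Hydride adds to each ketone from the face anti to the quasi-axial C4 (C6) aryl group, which gives the 3,4-cis carbinols required for both C3 centres (substrate-controlled carbonyl reduction).

Step 20
Reactants: 25 bis(4-aryl-2-methoxychroman-3-ol)
Product: 27 heptabenzyl ether of the target, via pentaphenol bis-methyl-ketal 26 (not isolated)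
Conditions: HCl (2 M) in MeOH–THF, 40 °C
Reagents that add atoms: none
Why: Acid removes the five MOM groups and ionizes each methyl ketal, and each C2 oxocarbenium ion is trapped by the ortho OH of the aryl group on C4, which can only reach it from its own face, so the two bicyclic ketals close with C2 fixed by C4 (transketalization).

Step 21
Reactants: 27 heptabenzyl ether of the target
Product: 28 CNP0338496.1
Conditions: H2 (1 atm), Pd(OH)2/C, THF–MeOH, rt
Reagents that add atoms: none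
Why: Hydrogenolysis cleaves the seven benzyl ethers and leaves the bicyclic ketals and carbinols intact.

**Compound list**
1 | 1,3-bis(methoxymethoxy)benzene | COCOc1cccc(OCOC)c1 | starting material
2 | 2-[3,5-bis(methoxymethoxy)phenyl]-4,4,5,5-tetramethyl-1,3,2-dioxaborolane | COCOc1cc(OCOC)cc(c1)B1OC(C)(C)C(C)(C)O1 | intermediate
3 | 3,5-bis(methoxymethoxy)phenol | COCOc1cc(O)cc(OCOC)c1 | intermediate
4 | 2-hydroxy-4,6-bis(methoxymethoxy)benzene-1,3-dicarbaldehyde | COCOc1cc(OCOC)c(C=O)c(O)c1C=O | intermediate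
5 | 2-(benzyloxy)-4,6-bis(methoxymethoxy)benzene-1,3-dicarbaldehyde | COCOc1cc(OCOC)c(C=O)c(OCc2ccccc2)c1C=O | intermediate
6 | 2-(benzyloxy)-4,6-dihydroxybenzene-1,3-dicarbaldehyde | Oc1cc(O)c(C=O)c(OCc2ccccc2)c1C=O | intermediate
7 | 1,2-bis(benzyloxy)benzene | c1ccc(cc1)COc1ccccc1OCc1ccccc1 | starting material
8 | 1-[3,4-bis(benzyloxy)phenyl]ethan-1-one | CC(=O)c1ccc(OCc2ccccc2)c(OCc2ccccc2)c1 | intermediate
9 | 3,4-bis(benzyloxy)benzaldehyde | O=Cc1ccc(OCc2ccccc2)c(OCc2ccccc2)c1 | intermediate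
10 | rac-1-[3,4-bis(benzyloxy)phenyl]prop-2-en-1-ol | C=CC(O)c1ccc(OCc2ccccc2)c(OCc2ccccc2)c1 | intermediate
11 | (S)-[3,4-bis(benzyloxy)phenyl][(2R)-oxiran-2-yl]methanol | O[C@@H](c1ccc(OCc2ccccc2)c(OCc2ccccc2)c1)[C@H]1CO1 | intermediate
12 | (2R)-2-{(R)-[3,4-bis(benzyloxy)phenyl][3,5-bis(methoxymethoxy)phenoxy]methyl}oxirane | COCOc1cc(OCOC)cc(c1)O[C@H](c1ccc(OCc2ccccc2)c(OCc2ccccc2)c1)[C@H]1CO1 | intermediate
13 | (2R,3R)-2-[3,4-bis(benzyloxy)phenyl]-5,7-bis(methoxymethoxy)chroman-3-ol | COCOc1cc(OCOC)c2c(c1)O[C@H](c1ccc(OCc3ccccc3)c(OCc3ccccc3)c1)[C@H](O)C2 | intermediate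
14 | (2R,3R)-2-[3,4-bis(benzyloxy)phenyl]-8-bromo-5,7-bis(methoxymethoxy)chroman-3-ol | COCOc1cc(OCOC)c2c(c1Br)O[C@H](c1ccc(OCc3ccccc3)c(OCc3ccccc3)c1)[C@H](O)C2 | intermediate
15 | 1-[3,4-bis(benzyloxy)phenyl]-2-{(2R,3R)-2-[3,4-bis(benzyloxy)phenyl]-3-hydroxy-5,7-bis(methoxymethoxy)chroman-8-yl}ethan-1-one | COCOc1cc(OCOC)c2c(c1CC(=O)c1ccc(OCc3ccccc3)c(OCc3ccccc3)c1)O[C@H](c1ccc(OCc3ccccc3)c(OCc3ccccc3)c1)[C@H](O)C2 | intermediate
16 | 1,3,5-tris(methoxymethoxy)benzene | COCOc1cc(OCOC)cc(OCOC)c1 | intermediate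
17 | 2-bromo-1,3,5-tris(methoxymethoxy)benzene | COCOc1cc(OCOC)c(Br)c(OCOC)c1 | intermediate
18 | 1-[3,4-bis(benzyloxy)phenyl]-2-[2,4,6-tris(methoxymethoxy)phenyl]ethan-1-one | COCOc1cc(OCOC)c(CC(=O)c2ccc(OCc3ccccc3)c(OCc3ccccc3)c2)c(OCOC)c1 | intermediate
19 | 2-(benzyloxy)-3-{3-[3,4-bis(benzyloxy)phenyl]-1-hydroxy-3-oxo-2-[2,4,6-tris(methoxymethoxy)phenyl]propyl}-4,6-dihydroxybenzaldehyde (diastereomers) | O=Cc1c(O)cc(O)c(C(O)C(c2c(OCOC)cc(OCOC)cc2OCOC)C(=O)c2ccc(OCc3ccccc3)c(OCc3ccccc3)c2)c1OCc1ccccc1 | intermediate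
20 | 5-(benzyloxy)-2-[3,4-bis(benzyloxy)phenyl]-7-hydroxy-2-methoxy-3-[2,4,6-tris(methoxymethoxy)phenyl]-2H-chromene-6-carbaldehyde (C2 epimers) | COC1(c7ccc(OCc6ccccc6)c(OCc6ccccc6)c7)Oc2cc(O)c(C=O)c(OCc6ccccc6)c2C=C1c4c(OCOC)cc(OCOC)cc4OCOC | intermediate
21 | aldol adduct of 20 and 15: the 6-formyl group of 20 has become CH(OH)–CH(lower flavan-8-yl)–C(=O)[3,4-bis(benzyloxy)phenyl] (diastereomers) | COC1(c7ccc(OCc6ccccc6)c(OCc6ccccc6)c7)Oc2cc(O)c(C(O)C(c4c(OCOC)cc(OCOC)c5c4O[C@H](c7ccc(OCc6ccccc6)c(OCc6ccccc6)c7)[C@H](O)C5)C(=O)c7ccc(OCc6ccccc6)c(OCc6ccccc6)c7)c(OCc6ccccc6)c2C=C1c4c(OCOC)cc(OCOC)cc4OCOC | intermediate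
22 | 5-(benzyloxy)-2,8-bis[3,4-bis(benzyloxy)phenyl]-2,8-dimethoxy-3-{(2R,3R)-2-[3,4-bis(benzyloxy)phenyl]-3-hydroxy-5,7-bis(methoxymethoxy)chroman-8-yl}-7-[2,4,6-tris(methoxymethoxy)phenyl]-2H,8H-pyrano[3,2-g]chromene (C2/C8 epimers) | COC1(c7ccc(OCc6ccccc6)c(OCc6ccccc6)c7)Oc2cc3OC(OC)(c7ccc(OCc6ccccc6)c(OCc6ccccc6)c7)C(c4c(OCOC)cc(OCOC)c5c4O[C@H](c7ccc(OCc6ccccc6)c(OCc6ccccc6)c7)[C@H](O)C5)=Cc3c(OCc6ccccc6)c2C=C1c4c(OCOC)cc(OCOC)cc4OCOC | intermediate
23 | 3,4:6,7-bis-epoxide of 22, each oxirane oxygen on the face opposite to the one the migrating aryl group ends on (C2/C8 epimers) | COC1(c7ccc(OCc6ccccc6)c(OCc6ccccc6)c7)Oc2cc3OC(OC)(c7ccc(OCc6ccccc6)c(OCc6ccccc6)c7)[C@@]8(c4c(OCOC)cc(OCOC)c5c4O[C@H](c7ccc(OCc6ccccc6)c(OCc6ccccc6)c7)[C@H](O)C5)O[C@H]8c3c(OCc6ccccc6)c2[C@@H]9O[C@@]91c4c(OCOC)cc(OCOC)cc4OCOC | intermediate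
24 | 5-(benzyloxy)-2,8-bis[3,4-bis(benzyloxy)phenyl]-2,8-dimethoxy-4-(lower flavan-8-yl)-6-[2,4,6-tris(methoxymethoxy)phenyl]pyrano[3,2-g]chromene-3,7(4H,6H)-dione; C4 and C6 configured as C4 of the middle and upper units of 28 (C2/C8 epimers) | COC1(c7ccc(OCc6ccccc6)c(OCc6ccccc6)c7)Oc2cc3OC(OC)(c7ccc(OCc6ccccc6)c(OCc6ccccc6)c7)C(=O)[C@H](c4c(OCOC)cc(OCOC)c5c4O[C@H](c7ccc(OCc6ccccc6)c(OCc6ccccc6)c7)[C@H](O)C5)c3c(OCc6ccccc6)c2[C@@H](c4c(OCOC)cc(OCOC)cc4OCOC)C1=O | intermediate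
25 | 3,7-diol from 24, each OH cis to the neighbouring 4- or 6-aryl group (C2/C8 epimers) | COC1(c7ccc(OCc6ccccc6)c(OCc6ccccc6)c7)Oc2cc3OC(OC)(c7ccc(OCc6ccccc6)c(OCc6ccccc6)c7)[C@H](O)[C@H](c4c(OCOC)cc(OCOC)c5c4O[C@H](c7ccc(OCc6ccccc6)c(OCc6ccccc6)c7)[C@H](O)C5)c3c(OCc6ccccc6)c2[C@@H](c4c(OCOC)cc(OCOC)cc4OCOC)[C@H]1O | intermediate
26 | 25 without its five MOM groups (pentaphenol, both methyl ketals still in place) | COC1(c7ccc(OCc6ccccc6)c(OCc6ccccc6)c7)Oc2cc3OC(OC)(c7ccc(OCc6ccccc6)c(OCc6ccccc6)c7)[C@H](O)[C@H](c4c(O)cc(O)c5c4O[C@H](c7ccc(OCc6ccccc6)c(OCc6ccccc6)c7)[C@H](O)C5)c3c(OCc6ccccc6)c2[C@@H](c4c(O)cc(O)cc4O)[C@H]1O | intermediate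
27 | target carrying seven benzyl ethers (six on the three catechol rings, one on the 5-OH of the middle unit) | Oc1cc(O)c2c(c1)O[C@@]1(c3ccc(OCc5ccccc5)c(OCc5ccccc5)c3)Oc3cc4c(c(OCc5ccccc5)c3[C@@H]2[C@H]1O)[C@H]1c2c(cc(O)c3c2O[C@H](c2ccc(OCc5ccccc5)c(OCc5ccccc5)c2)[C@H](O)C3)O[C@@](c2ccc(OCc5ccccc5)c(OCc5ccccc5)c2)(O4)[C@@H]1O | intermediate
28 | CNP0338496.1 | Oc1cc(O)c2c(c1)O[C@@]1(c3ccc(O)c(O)c3)Oc3cc4c(c(O)c3[C@@H]2[C@H]1O)[C@H]1c2c(cc(O)c3c2O[C@H](c2ccc(O)c(O)c2)[C@H](O)C3)O[C@@](c2ccc(O)c(O)c2)(O4)[C@@H]1O | target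

**Totals**
Total steps: 21. Longest linear sequence: 12 steps (7 → 9 → 10 → 11 → 12 → 13 → 14 → 15 → 22 → 24 → 25 → 27 → 28).

**Steps most likely to fail**

Step 18 (the new epoxidation/1,2-aryl shift). The racemic ketal centres of 22 may erode the catalyst's face selectivity, the Lewis acid may ionize the methyl ketal instead of the epoxide, and the epoxide may open at C3 instead of C4. Fallback by known chemistry, setting out from 5, 8, 16 and 13: Claisen–Schmidt condensation of 5 with two equivalents of 8 (KOH, EtOH) gives the bis-chalcone F1. Juliá–Colonna epoxidation (poly-L-leucine, urea–H2O2, DBU, THF) gives the (2R,3S)-configured bis-epoxy ketone F2. Lewis acid Friedel–Crafts opening at the benzylic carbon with inversion (BF3·OEt2, CH2Cl2, −78 °C), first by 16, gives the mono-adduct F3, and then by C8 of 13 gives the bis(α-hydroxy ketone) F4. HCl in MeOH–THF removes all MOM groups and closes both ketals, which brings the sequence back to the route at 27.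

Step 12 (α-arylation with a hindered, di-ortho-substituted bromoflavan that carries a free hydroxyl). Fallback, setting out from 14 and 9: Corey–Chaykovsky methylenation of 9 (trimethylsulfonium iodide, NaH, DMSO) gives the aryl oxirane F5. Bromine–lithium exchange on 14 (t-BuLi, 3 equiv, THF, −78 °C), then CuI (cat.) and F5, opens the oxirane at its CH2 terminus to give the benzylic alcohol F6. MnO2 oxidizes only the benzylic carbinol and returns to the route at 15.

Step 2 (second ortho-formylation of a phenol already deactivated by the first formyl group). Fallback, setting out from 3: amine-mediated ortho-selective dibromination (NBS, i-Pr2NH, CH2Cl2) gives the dibromophenol F7. Benzylation (BnBr, K2CO3) gives the dibromo benzyl ether F8. Double bromine–lithium exchange (t-BuLi, THF, −78 °C) and DMF quench return to the route at 5.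

Further compounds
F1 | step 18 | (2E,2′E)-3,3′-[2-(benzyloxy)-4,6-bis(methoxymethoxy)-1,3-phenylene]bis{1-[3,4-bis(benzyloxy)phenyl]prop-2-en-1-one} | COCOc1cc(OCOC)c(/C=C/C(=O)c7ccc(OCc6ccccc6)c(OCc6ccccc6)c7)c(OCc6ccccc6)c1/C=C/C(=O)c7ccc(OCc6ccccc6)c(OCc6ccccc6)c7
F2 | step 18 | bis-epoxide of F1, each oxirane (2R,3S) with C2 the carbon bearing the aroyl group | COCOc1cc(OCOC)c([C@@H]8O[C@H]8C(=O)c7ccc(OCc6ccccc6)c(OCc6ccccc6)c7)c(OCc6ccccc6)c1[C@@H]8O[C@H]8C(=O)c7ccc(OCc6ccccc6)c(OCc6ccccc6)c7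
F3 | step 18 | mono-adduct: one oxirane of F2 opened at the benzylic carbon by 2,4,6-tris(methoxymethoxy)phenyl to the α-hydroxy ketone, the other oxirane intact | COCOc1cc(OCOC)c([C@@H]8O[C@H]8C(=O)c7ccc(OCc6ccccc6)c(OCc6ccccc6)c7)c(OCc6ccccc6)c1[C@@H](c4c(OCOC)cc(OCOC)cc4OCOC)[C@@H](O)C(=O)c7ccc(OCc6ccccc6)c(OCc6ccccc6)c7
F4 | step 18 | bis(α-hydroxy ketone): second oxirane opened by C8 of 13 | COCOc1cc(OCOC)c([C@@H](c4c(OCOC)cc(OCOC)c5c4O[C@H](c7ccc(OCc6ccccc6)c(OCc6ccccc6)c7)[C@H](O)C5)[C@@H](O)C(=O)c7ccc(OCc6ccccc6)c(OCc6ccccc6)c7)c(OCc6ccccc6)c1[C@@H](c4c(OCOC)cc(OCOC)cc4OCOC)[C@@H](O)C(=O)c7ccc(OCc6ccccc6)c(OCc6ccccc6)c7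
F5 | step 12 | rac-2-[3,4-bis(benzyloxy)phenyl]oxirane | C1OC1c1ccc(OCc2ccccc2)c(OCc2ccccc2)c1
F6 | step 12 | 1-[3,4-bis(benzyloxy)phenyl]-2-{(2R,3R)-2-[3,4-bis(benzyloxy)phenyl]-3-hydroxy-5,7-bis(methoxymethoxy)chroman-8-yl}ethan-1-ol (carbinol epimers) | COCOc1cc(OCOC)c2c(c1CC(O)c1ccc(OCc3ccccc3)c(OCc3ccccc3)c1)O[C@H](c1ccc(OCc3ccccc3)c(OCc3ccccc3)c1)[C@H](O)C2
F7 | step 2 | 2,6-dibromo-3,5-bis(methoxymethoxy)phenol | COCOc1cc(OCOC)c(Br)c(O)c1Br
F8 | step 2 | 2-(benzyloxy)-1,3-dibromo-4,6-bis(methoxymethoxy)benzene | COCOc1cc(OCOC)c(Br)c(OCc2ccccc2)c1Br
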